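All runs were computed with constants of no real substance; noise was put on by code.

If a catalyst can die in the flask, the yield is a race, and at each moment one catalyst stands at a fork: turn over once more, or become spent catalyst.

the same everywhere: free catalyst 5 mol%
- beta: substrate 0.020 M; coupling partner 2 equiv; temperature 20 °C; the very flask that is asked about, followed so far
- theta: substrate 0.010 M; coupling partner 2 equiv; temperature 26 °C; run made earlier
- flask: substrate 0.020 M; coupling partner 2.00 equiv; temperature 20 °C; time 2.5 d

| run | time / h | target / % |
|---|---|---|
| beta | 4.00 | 21 |
| beta | 8.00 | 40 |
| beta | 15.0 | 53 |
| beta | 25.0 | 66 |
| beta | 50.0 | 77 |
| theta | 1.50 | 6 |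
| theta | 3.00 | 9 |
| theta | 5.00 | 15 |
| theta | 6.00 | 14 |
| theta | 8.00 | 22 |

(scatter of a reading: 2 percentage points)

* target, in percent of the substrate first charged, at 2.5 d
* what to do for the largest gain in target; "none" if nothing gains more than 2 percentage points (east / west / north / north-east / south-east / none)
* target present, with what was taken out counted in, in percent of the substrate first charged, after west
* target present, with what was taken out counted in, in percent of the substrate first charged, after south-east

- east: at 2.5 d add coupling partner, 100% of the amount charged, then wait 20 h
- west: at 2.5 d take out 90% of the target then present, then wait 20 h
- north: at 2.5 d raise the temperature by 15 K, then wait 20 h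
- north-east: at 2.5 d add free catalyst, 100% of the amount charged, then wait 20 h
- south-east: change nothing and wait 20 h more

- what is taken out of target is counted as made
- steps thought possible: free catalyst -> spent catalyst; substrate + coupling partner + free catalyst -> target + free catalyst
- additions bring no volume worth counting

Two of us read beta, the flask asked about, followed up to 50.0 h. We both let free catalyst die at a steady fractional rate. We part on the working step: the forecaster lets its rate follow substrate times partner times free catalyst, while I let it follow partner times free catalyst, with substrate making no difference. Theta differs from beta in amount and in temperature together, so I leave it aside.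

This is my own reckoning. Let L be the logarithm of partner charged over partner left; on my view L grows in step with the catalyst's summed working time. With 2.00 equiv, partner left as a fraction p of its charge falls by half the fraction of substrate converted. The readings give L = 0.400 at 25.0 h and 0.486 at 50.0 h, twice that time. The second stretch adds 0.214 of what the first added, and that ratio is also the catalyst surviving a stretch, which reads as a half-life of 11.2 h. So on my view, and as a reading from these two scattered points, L stops near 0.509: this is the reach, the final L that one charge of catalyst can bring before it dies, a turnover number in logarithmic form.

At 2.5 d beta then holds 78.3% by my reckoning, with 0.0126 of reach unused. Waiting gains 1.1 percentage points, less than the margin, and west gains the same, as no step takes target back. Substrate is gone when p reaches half, which needs 0.196 more of L. By my reckoning a fresh charge brings 0.361 within 20 h, more than needed, so I choose north-east.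

The forecast gives 79.5%, north-east, and 82% for both west and south-east, on “a catalyst half-life near 25 h”. We choose alike, but its wait gains 2.5 points, more than mine.

The flask gives 75.6% at 2.5 d; west and south-east each give 76.5%, a gain of 0.87 points, and north-east gains 24 points.

    free catalyst → spent catalyst (k = 1.80 × 10⁻⁵ s⁻¹, Ea = 104 kJ mol⁻¹)
    substrate + coupling partner + free catalyst → target + free catalyst, rate k2*[substrate]*[coupling partner]*[free catalyst]/(1 + ([substrate]/sat2)) (0.310 mM, k = 29.0 M⁻² s⁻¹, Ea = 36.0 kJ mol⁻¹)
    (constants at 20 °C)

The substrate-times-partner form holds for substrate well below 0.31 mM, and this flask still held 4.88 mM at 60.0 h, more than that. At 35 °C the two activation energies divide the reach by 3.89, to 0.131, which puts target near 24.6%. The same flask run at 35 °C stands at 23.7% after 60.0 h.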